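**Plan**

1. Retrosynthesis: the three ester C–O bonds are cut first (acetate at O3, the two (R)-2-methylbutanoates at O4 and O5); the C4–O and C5–O bonds are then traced back to C–acetyl bonds (Baeyer–Villiger); last, the ring bonds C3–C4 and C5–C6 are cut together (Diels–Alder).
2. Enabling feature: the cyclohexene ring C1–C6 has its only double bond C1=C2 between C6 and C3, with trans oxygens at C4/C5 and a cis oxygen at C3. This is the retron of an endo [4+2] addition of an (E)-1,2-diacylethene to an (E)-1-oxy-3-methoxycarbonyl diene.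
3. Forward: a Wittig-derived enal (C6–C1(CO2Me)=C2–C3HO) becomes its silyl dienol ether; (E)-hex-3-ene-2,5-dione supplies C4–C5, its two acetyl groups serving as activating groups and as masked oxygens; one catalytic asymmetric cycloaddition closes the only ring.
4. Then: double Baeyer–Villiger oxidation (acetyl to acetoxy with retention), methanolysis, esterification with (R)-2-methylbutanoic acid, and exchange of the C3 silyl ether for acetate.
5. Stereochemistry: C3, C4 and C5 are all set in the cycloaddition (trans C4/C5 from the E-alkene, cis C3/C4 from endo addition, absolute sense from a chiral oxazaborolidinium catalyst) and carried through unchanged; the two side-chain centres are bought as (R)-2-methylbutanoic acid.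

Key step: step 4

Remark: the SMILES is read as a (3R,4S,5R)-cyclohexene (shikimate configuration: 3,4-cis, 4,5-trans) with acetate on O3 and (2R)-2-methylbutanoate on O4 and O5; C1 bears CO2Me, C2 is the alkene CH, C6 is the CH2.

**Route**

Step 1
Reactants: 1 methyl 2-(triphenyl-λ5-phosphanylidene)propanoate; 2 2,2-dimethoxyacetaldehyde
Product: 4 methyl (2E)-2-methyl-4-oxobut-2-enoate, via methyl (2E)-4,4-dimethoxy-2-methylbut-2-enoate 3 (not isolated)
Conditions: CH2Cl2, rt; then 1 M HCl, THF, rt
Reagents that add atoms: water, SMILES: O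
Why: Wittig olefination with a stabilised α-methyl ylide should be E-selective for the trisubstituted enoate and tolerates the aqueous aldehyde, and dilute acid then hydrolyses the dimethyl acetal to the enal without touching the methyl ester; no stereocentre is formed.

Step 2
Reactants: 4 methyl (2E)-2-methyl-4-oxobut-2-enoate
Product: 5 methyl (3E)-2-methylidene-4-{[tri(propan-2-yl)silyl]oxy}but-3-enoate
Conditions: iPr3SiOTf, Et3N, Et2O, 0 °C to rt; filtered through basic alumina and used at once
Reagents that add atoms: tri(propan-2-yl)silyl trifluoromethanesulfonate, SMILES: CC(C)[Si](OS(=O)(=O)C(F)(F)F)(C(C)C)C(C)C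
Why: Soft enolisation (O-silylation of the enal, then γ-deprotonation of the C6 methyl group by the amine) should give the silyl dienol ether, mainly as the (E)-enol ether needed for cycloaddition; the diene is used fresh because 2-alkoxycarbonyl dienes dimerise on standing.

Step 3
Reactants: 6 2,5-dimethylfuran
Product: 8 (3E)-hex-3-ene-2,5-dione, via (3Z)-hex-3-ene-2,5-dione 7 (not isolated)
Conditions: mCPBA, CH2Cl2, 0 °C; then I2 (cat.), CH2Cl2, rt, daylight
Reagents that add atoms: mCPBA (3-chloroperoxybenzoic acid), SMILES: OOC(=O)c1cccc(Cl)c1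
Why: Peracid oxidation opens a 2,5-dialkylfuran to the cis-enedione (oxidative furan ring opening), and iodine-catalysed isomerisation should then give the more stable trans isomer.

Step 4
Reactants: 5 methyl (3E)-2-methylidene-4-{[tri(propan-2-yl)silyl]oxy}but-3-enoate; 8 (3E)-hex-3-ene-2,5-dione
Product: 9 methyl (3R,4S,5R)-4,5-diacetyl-3-{[tri(propan-2-yl)silyl]oxy}cyclohex-1-ene-1-carboxylate
Conditions: (R)-3,3-diphenyl-1-(2-methylphenyl)hexahydropyrrolo[1,2-c][1,3,2]oxazaborole (20 mol%), HN(SO2CF3)2 (18 mol%), CH2Cl2, −78 to −40 °C; Et3N quench, buffered silica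
Reagents that add atoms: none
Why: The N-protonated oxazaborolidine is a chiral cationic boron Lewis acid that binds one acetyl oxygen of 8 (s-trans enone, α-C–H···O contact) and lowers its LUMO, so that diene 5 adds in a concerted but asynchronous [4+2] cycloaddition in which C6–C5 forms ahead of C3–C4. The closest known reaction type is the cationic oxazaborolidine-catalysed Diels–Alder addition of enones, quinones and fumarates to silyloxy dienes. The cyclohexene ring closes by intermolecular suprafacial–suprafacial [4+2] cycloaddition, which leaves the C1=C2 double bond exactly where the target has it. C4 and C5 should come out trans because the E geometry of 8 is transferred stereospecifically, and C3 cis to C4 because the boron-bound acetyl group sits endo under the (E)-silyloxy diene; the absolute sense is set by the catalyst, whose aryl groups shield one face of the bound enone, and by analogy with the sense in which this (R)-configured catalyst adds dienes to acrylates and enones the (3R,4S,5R) adduct is expected, the (S)-configured catalyst being the remedy if the sense proves opposite. The step needs ortho regiochemistry, endo selectivity and facial selectivity: the silyloxy group at C3 and the ester at C1 both place the larger HOMO coefficient on C6, complexation of a single carbonyl secures endo addition of that acetyl group, and the bulky triisopropylsilyl group should suppress silyl transfer and the racemic silyl-cation pathway.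

Step 5
Reactants: 9 methyl (3R,4S,5R)-4,5-diacetyl-3-{[tri(propan-2-yl)silyl]oxy}cyclohex-1-ene-1-carboxylate
Product: 10 methyl (3R,4S,5R)-4,5-bis(acetyloxy)-3-{[tri(propan-2-yl)silyl]oxy}cyclohex-1-ene-1-carboxylate
Conditions: mCPBA (4 equiv), CF3CO2H (cat.), CH2Cl2, 0 °C to rt
Reagents that add atoms: mCPBA (3-chloroperoxybenzoic acid), SMILES: OOC(=O)c1cccc(Cl)c1
Why: Double Baeyer–Villiger oxidation, in which the secondary ring carbon should migrate in preference to methyl with retention of configuration, turns the trans-diacetyl pattern into the trans-diacetate, while the electron-poor conjugated C1=C2 bond should resist epoxidation.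

Step 6
Reactants: 10 methyl (3R,4S,5R)-4,5-bis(acetyloxy)-3-{[tri(propan-2-yl)silyl]oxy}cyclohex-1-ene-1-carboxylate
Product: 11 methyl (3R,4S,5R)-4,5-dihydroxy-3-{[tri(propan-2-yl)silyl]oxy}cyclohex-1-ene-1-carboxylate
Conditions: K2CO3 (0.2 equiv), MeOH, 0 °C
Reagents that add atoms: none
Why: Carbonate-catalysed transesterification (Zemplén-type methanolysis) should remove both acetates as methyl acetate, the methyl ester can only exchange with methanol, and the silyl ether and all stereocentres are untouched.

Step 7
Reactants: 11 methyl (3R,4S,5R)-4,5-dihydroxy-3-{[tri(propan-2-yl)silyl]oxy}cyclohex-1-ene-1-carboxylate; 12 (2R)-2-methylbutanoic acid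
Product: 13 methyl (3R,4S,5R)-4,5-bis{[(2R)-2-methylbutanoyl]oxy}-3-{[tri(propan-2-yl)silyl]oxy}cyclohex-1-ene-1-carboxylate
Conditions: 12 (3 equiv), N,N'-dicyclohexylcarbodiimide (3 equiv), 4-(dimethylamino)pyridine (0.3 equiv), CH2Cl2, 0 °C to rt
Reagents that add atoms: none
Why: Steglich esterification should acylate both secondary hydroxyls at oxygen, so the ring centres are retained, and the α-branched aliphatic acid is not expected to racemise under carbodiimide activation.

Step 8
Reactants: 13 methyl (3R,4S,5R)-4,5-bis{[(2R)-2-methylbutanoyl]oxy}-3-{[tri(propan-2-yl)silyl]oxy}cyclohex-1-ene-1-carboxylate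
Product: 14 methyl (3R,4R,5R)-3-hydroxy-4,5-bis{[(2R)-2-methylbutanoyl]oxy}cyclohex-1-ene-1-carboxylate
Conditions: HF·pyridine, pyridine, THF, 0 °C to rt
Reagents that add atoms: none
Why: Fluoride-mediated desilylation in a buffered, non-basic medium should free the allylic C3 hydroxyl while suppressing migration of the neighbouring cis C4 acyl group; the change of the C4 descriptor to R is only a change of substituent priorities.

Step 9
Reactants: 14 methyl (3R,4R,5R)-3-hydroxy-4,5-bis{[(2R)-2-methylbutanoyl]oxy}cyclohex-1-ene-1-carboxylate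
Product: 15 methyl (3R,4S,5R)-3-(acetyloxy)-4,5-bis{[(2R)-2-methylbutanoyl]oxy}cyclohex-1-ene-1-carboxylate (target, CNP0132712.1)
Conditions: Ac2O, pyridine, 4-(dimethylamino)pyridine (cat.), CH2Cl2, 0 °C
Reagents that add atoms: acetic anhydride, SMILES: CC(=O)OC(C)=O
Why: Nucleophile-catalysed O-acetylation of the allylic alcohol at low temperature should outrun acyl migration and completes the triester with retention at C3.

**Compound list**

1 | methyl 2-(triphenyl-λ5-phosphanylidene)propanoate | COC(=O)C(C)=P(c1ccccc1)(c1ccccc1)c1ccccc1 | starting material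
2 | 2,2-dimethoxyacetaldehyde | COC(OC)C=O | starting material
3 | methyl (2E)-4,4-dimethoxy-2-methylbut-2-enoate | COC(=O)/C(C)=C/C(OC)OC | intermediate
4 | methyl (2E)-2-methyl-4-oxobut-2-enoate | COC(=O)/C(C)=C/C=O | intermediate
5 | methyl (3E)-2-methylidene-4-{[tri(propan-2-yl)silyl]oxy}but-3-enoate | C=C(C(=O)OC)/C=C/O[Si](C(C)C)(C(C)C)C(C)C | intermediate
6 | 2,5-dimethylfuran | Cc1ccc(C)o1 | starting material
7 | (3Z)-hex-3-ene-2,5-dione | CC(=O)/C=C\C(C)=O | intermediate
8 | (3E)-hex-3-ene-2,5-dione | CC(=O)/C=C/C(C)=O | intermediate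
9 | methyl (3R,4S,5R)-4,5-diacetyl-3-{[tri(propan-2-yl)silyl]oxy}cyclohex-1-ene-1-carboxylate | CC(=O)[C@@H]1[C@H](O[Si](C(C)C)(C(C)C)C(C)C)C=C(C(=O)OC)C[C@H]1C(C)=O | intermediate
10 | methyl (3R,4S,5R)-4,5-bis(acetyloxy)-3-{[tri(propan-2-yl)silyl]oxy}cyclohex-1-ene-1-carboxylate | CC(=O)O[C@@H]1[C@H](O[Si](C(C)C)(C(C)C)C(C)C)C=C(C(=O)OC)C[C@H]1OC(C)=O | intermediate
11 | methyl (3R,4S,5R)-4,5-dihydroxy-3-{[tri(propan-2-yl)silyl]oxy}cyclohex-1-ene-1-carboxylate | O[C@@H]1[C@H](O[Si](C(C)C)(C(C)C)C(C)C)C=C(C(=O)OC)C[C@H]1O | intermediate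
12 | (2R)-2-methylbutanoic acid | CC[C@@H](C)C(=O)O | starting material
13 | methyl (3R,4S,5R)-4,5-bis{[(2R)-2-methylbutanoyl]oxy}-3-{[tri(propan-2-yl)silyl]oxy}cyclohex-1-ene-1-carboxylate | CC[C@@H](C)C(=O)O[C@@H]1[C@H](O[Si](C(C)C)(C(C)C)C(C)C)C=C(C(=O)OC)C[C@H]1OC(=O)[C@H](C)CC | intermediate
14 | methyl (3R,4R,5R)-3-hydroxy-4,5-bis{[(2R)-2-methylbutanoyl]oxy}cyclohex-1-ene-1-carboxylate | CC[C@@H](C)C(=O)O[C@@H]1[C@H](O)C=C(C(=O)OC)C[C@H]1OC(=O)[C@H](C)CC | intermediate
15 | methyl (3R,4S,5R)-3-(acetyloxy)-4,5-bis{[(2R)-2-methylbutanoyl]oxy}cyclohex-1-ene-1-carboxylate | CC[C@@H](C)C(=O)O[C@@H]1[C@H](OC(C)=O)C=C(C(=O)OC)C[C@H]1OC(=O)[C@H](C)CC | target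

**Step count**

Total steps: 9. Longest linear sequence: 8 (steps 1, 2, 4, 5, 6, 7, 8, 9); step 3 is the convergent branch.

**Steps most likely to fail, with fallbacks**

Step 4 (key cycloaddition). What may go wrong: erosion of enantioselectivity through an achiral proton- or silyl-cation-catalysed background reaction, incomplete endo control, or loss of diene 5 by self-dimerisation or Mukaiyama–Michael addition. The fallback sets out from 5 and 8 and returns at 13. Catalyst control is given up and the cycloaddition is promoted by the achiral Lewis acid Me2AlCl in CH2Cl2 at −78 °C, which should still enforce the ortho, endo mode and give 9 as the racemate, that is, together with its enantiomer methyl (3S,4R,5S)-4,5-diacetyl-3-{[tri(propan-2-yl)silyl]oxy}cyclohex-1-ene-1-carboxylate F1. The mixture is taken through the conditions of steps 5 and 6, which should give 10 and 11 accompanied by methyl (3S,4R,5S)-4,5-bis(acetyloxy)-3-{[tri(propan-2-yl)silyl]oxy}cyclohex-1-ene-1-carboxylate F2 and methyl (3S,4R,5S)-4,5-dihydroxy-3-{[tri(propan-2-yl)silyl]oxy}cyclohex-1-ene-1-carboxylate F3. Esterification with 12 as in step 7 turns the enantiomers into diastereomers, 13 and methyl (3S,4R,5S)-4,5-bis{[(2R)-2-methylbutanoyl]oxy}-3-{[tri(propan-2-yl)silyl]oxy}cyclohex-1-ene-1-carboxylate F4, which are separated by chromatography; 13 then re-enters the route.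

Step 5 (double Baeyer–Villiger oxidation). What may go wrong: stalling after the first oxygen insertion, because the second migrating carbon is deactivated by the new neighbouring acetoxy group, or acid-induced β-elimination of the silyloxy group next to the ketone. The fallback sets out from 9 and returns at 10. Both ketones are methylenated under non-basic Takai–Lombardo conditions (CH2Br2, Zn, TiCl4, THF) to methyl (3R,4R,5R)-4,5-di(prop-1-en-2-yl)-3-{[tri(propan-2-yl)silyl]oxy}cyclohex-1-ene-1-carboxylate F5. The two 1,1-disubstituted alkenes are ozonised in CH2Cl2/MeOH at −78 °C (the conjugated C1=C2 bond should react far more slowly) to the bis(α-methoxy hydroperoxide) methyl (3R,4S,5R)-4,5-bis(1-hydroperoxy-1-methoxyethyl)-3-{[tri(propan-2-yl)silyl]oxy}cyclohex-1-ene-1-carboxylate F6. Ac2O, Et3N and 4-(dimethylamino)pyridine then trigger the Criegee rearrangement, again with migration of the ring carbon with retention, to give 10.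

Step 8 (desilylation). What may go wrong: migration of the C4 acyl group onto the freed cis C3 hydroxyl, or sluggish cleavage of the hindered silyl ether. The fallback sets out from 13 and returns at 15. The silyl ether is exchanged for acetate without ever freeing the alcohol, by acetolysis with Ac2O and catalytic FeCl3 in CH2Cl2 at 0 °C. Further compound on this path: none F0.

**Further compounds**

F1 | step 4 | methyl (3S,4R,5S)-4,5-diacetyl-3-{[tri(propan-2-yl)silyl]oxy}cyclohex-1-ene-1-carboxylate | CC(=O)[C@H]1[C@@H](O[Si](C(C)C)(C(C)C)C(C)C)C=C(C(=O)OC)C[C@@H]1C(C)=O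
F2 | step 4 | methyl (3S,4R,5S)-4,5-bis(acetyloxy)-3-{[tri(propan-2-yl)silyl]oxy}cyclohex-1-ene-1-carboxylate | CC(=O)O[C@H]1[C@@H](O[Si](C(C)C)(C(C)C)C(C)C)C=C(C(=O)OC)C[C@@H]1OC(C)=O
F3 | step 4 | methyl (3S,4R,5S)-4,5-dihydroxy-3-{[tri(propan-2-yl)silyl]oxy}cyclohex-1-ene-1-carboxylate | O[C@H]1[C@@H](O[Si](C(C)C)(C(C)C)C(C)C)C=C(C(=O)OC)C[C@@H]1O
F4 | step 4 | methyl (3S,4R,5S)-4,5-bis{[(2R)-2-methylbutanoyl]oxy}-3-{[tri(propan-2-yl)silyl]oxy}cyclohex-1-ene-1-carboxylate | CC[C@@H](C)C(=O)O[C@H]1[C@@H](O[Si](C(C)C)(C(C)C)C(C)C)C=C(C(=O)OC)C[C@@H]1OC(=O)[C@H](C)CC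
F5 | step 5 | methyl (3R,4R,5R)-4,5-di(prop-1-en-2-yl)-3-{[tri(propan-2-yl)silyl]oxy}cyclohex-1-ene-1-carboxylate | CC(=C)[C@@H]1[C@H](O[Si](C(C)C)(C(C)C)C(C)C)C=C(C(=O)OC)C[C@H]1C(C)=C
F6 | step 5 | methyl (3R,4S,5R)-4,5-bis(1-hydroperoxy-1-methoxyethyl)-3-{[tri(propan-2-yl)silyl]oxy}cyclohex-1-ene-1-carboxylate | COC(C)(OO)[C@@H]1[C@H](O[Si](C(C)C)(C(C)C)C(C)C)C=C(C(=O)OC)C[C@H]1C(C)(OC)OO
F0 | step 8 | none | none
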